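# Proposed total synthesis of CNP0212201.1 (34)

## Analysis of the target

The target 34 is a bisabolane-type sesquiterpenoid with one carbocycle, a cyclohexane C1–C6 that carries a methyl group (C7) and a free tertiary hydroxyl on C1, an angelate on C2, an acetate on C3, chlorine on C6 and, on C4, the chain C8(=C9H2)–C10H(OAng)–C11H2–C12H(OH)–C13(OH)(C14H3)(C15H3). It has seven stereocentres, 1R, 2R, 3R, 4S and 6R on the ring and 10S and 12S in the chain, whose two secondary oxygens are 1,3-anti. On the ring, the oxygens on C1, C2 and C3 and the side chain on C4 lie on one face and the chlorine on the other, so that in the chair with the chain equatorial C1–OH, C3–OAc and C6–Cl are axial and chlorine is trans-diaxial to the C1 hydroxyl. The sensitive groups are the two (Z)-configured angelates, which isomerise to tiglates, the trans-chlorohydrin, which closes to an epoxide with base, the cis acyloxy/hydroxy array on C1–C3, which is prone to acyl shifts, the allylic C10 ester, and the C4–C8=C9 unit, which can move into conjugation whenever C3 is a ketone. The difficulty is to tell three neighbouring ring oxygens apart (free OH, angelate, acetate), to place chlorine trans to the tertiary hydroxyl, and to bring in a chain with two remote stereocentres and three more oxygens. The strategy rests on the C1–C2 bond: C1 and C2 are adjacent, cis-configured carbinol carbons, one of them tertiary, so both can be carbonyl carbons of one open chain, a C1 methyl ketone and a C2 aldehyde. The C1 oxygen is moreover trans to the C6 heteroatom, which is the relationship a reductive carbonyl coupling produces next to an α-silyloxy ketone. C3, finally, can be a ketone that is masked while the ring closes and later directs the side chain to C4.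

## Retrosynthetic reasoning

**C6–Cl and the side-chain diol (34 back to 32).** The trans-diaxial C1–OH/C6–Cl pair of 34 is what a chloride nucleophile leaves when it opens the C1–C6 epoxide 32 at its secondary carbon. Cutting C6–Cl last keeps the base-labile chlorohydrin out of every enolate, hydride and acylation step. The same acidic medium can then free the C12,C13-diol from its acetonide by way of 33. The forward reaction has to send chloride to C6 and not to the tertiary C1.

**The epoxide C6–O bond (32 back to 30 and 29).** Epoxide 32 comes from the trans-1,6-diol 30 by activating the secondary C6 hydroxyl in 31 and letting the C1 hydroxyl displace it. C6 is inverted here and again in the opening, so the C6 oxygen of the ring-forming step is replaced by chlorine with net retention. Diol 30 arises from 29 by one fluoride-mediated desilylation that frees exactly the two hydroxyls needed.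

**The angelate C–O bonds (29 back to 28 and 27).** Both angelates are cut together. In 27 the C2 and C10 oxygens carry the same 4-methoxybenzyl group, so one oxidative step gives diol 28 and one acylation gives 29. Placing these esters after all strongly basic steps protects their (Z) geometry.

**The C3 acetate and the C3–H bond (27 back to 26 and 25).** C3 is the only ring oxygen that enters as a ketone. Hydride addition to 25 gives 26, and acetylation gives 27. The C3 oxygen is therefore distinguished from the C2 oxygen by construction, not by a selective acylation.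

**The C4–C8 bond (25 back to 14 and 24).** This cut divides the molecule into a ring ketone 14 and a chain bromide 24 of similar size. C4 is α to the C3 ketone and C8 is an sp2 carbon, so the forward reaction is an enolate alkenylation. It must enolise 14 towards C4 and set C4 on protonation.

**The chain (24 back to 15).** In 24 the C10 carbinol is traced to the bromo enone 22 through 23 (reagent-controlled reduction). The bromoalkene is traced to enone 20 through 21, and C8/C9 to a vinyl addition on the Weinreb amide 19 (from 18). The two C13 methyl groups are traced to the lactone 17 and the dioxolanone 16, and C12 to L-malic acid 15.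

**Protecting groups on the ring (14 back to 11).** A cyclic acetal across C1/C2 would have to be removed by acid in the presence of the side-chain acetonide, and would free C1–OH and C2–OH together. Instead, the C2 oxygen of 11 is etherified as in 12 (it falls with the C10 ether), and the C1 oxygen is silylated as in 13 (it falls with the C6 silyl ether). The ketal is then hydrolysed to 14. Oxidation, fluoride and acid thus each serve one purpose.

**The C1–C2 bond (11 back to 10).** This is the central disconnection. It removes the ring and two stereocentres at once and leads to the open-chain keto aldehyde 10. Its only stereocentre, C6, controls C1, and through the cis-diol it controls C2. The C3 ketal carries no hydrogen and no stereocentre.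

**The open chain (10 back to 1).** Both carbonyl groups of 10 are released together from diene 9. The vinyl ketal of 9 comes from enone 8 and Weinreb amide 7 (from 6). The isopropenyl group comes from the acetyl lactone 4 through 5. Lactone 4 derives from the lactone acid 2 through 3, and 2 from D-glutamic acid 1, whose stereocentre becomes C6.

## Alternatives that were turned down

Alternative 1: The disconnection lies in the chain only. The C8–C10 and C11–C12 bonds are made in one operation and no ring bond is formed. In the forward step, the ring alkenyllithium A2 adds to vinylboronic acid pinacol ester A3 to give a boron ate complex. With palladium diacetate A5 and a chiral ferrocene-based bisphosphine ligand as the catalyst, the alkenylpalladium species formed from 2-methylprop-1-enyl triflate A4 attacks C11. C8 then shifts from boron to C10, giving the allylic boronate A1 with C10 set by the ligand.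
- For: the step is convergent, forms two C–C bonds and one stereocentre catalytically, and delivers the whole carbon skeleton with a C12=C13 alkene ready for dihydroxylation. On convergence and on catalytic control of C10 it is stronger than the chosen route, which spends four steps on C10.
- Against: it leaves the real problem, the ring, to an unspecified synthesis of A2 with three contiguous stereocentres. In A1 the C2 and C3 oxygens bear identical silyl groups, so the angelate/acetate differentiation is unsolved. The C1=C6 alkene must be turned into the trans-chlorohydrin late, with face and regiocontrol, next to two other alkenes. The migrating group is an α-branched alkenyl next to a ring stereocentre. The product is an allylic boronate that can undergo 1,3-shift.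
- In its place, the chosen strategy builds the ring with C1, C2 and C6 related in one step, differentiates C2 from C3 through the C3 ketone, and installs chlorine stereospecifically.

Alternative 2: The disconnection is the ring bond C4–C5 together with C6–Cl. In the forward step, manganese triacetate A7 oxidises an open-chain β-keto ester to the C4 radical, which attacks the terminal alkene carbon C5 in a 6-endo closure. The C6 radical takes chlorine from copper dichloride A8, giving the chloro keto ester A6.
- For: the ring and the C–Cl bond form in one step, without the desilylation, epoxide and opening sequence. In this it is shorter than the chosen route. Oxidative radical cyclisations ending in chlorine transfer are a known class.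
- Against: chlorine transfer to a secondary cyclohexyl radical has no secure element that puts chlorine trans to the C1 oxygen, and 5-exo closure competes. The secondary chloride then has to survive the reduction at C3 and the whole linear growth of C8–C13 from the C4 ester. That growth involves organometallic steps, a methylenation and two new stereocentres, while the chloride sits γ to an enolisable position where 1,3-elimination threatens. The C1/C2 stereocentres must come from a separate source.
- In its place, the chosen strategy introduces chlorine after the last basic step with defined configuration, and attaches a complete, stereodefined chain in one coupling.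

Alternative 3: The disconnection is the ring bond C5–C6. In the forward step, samarium diiodide A10 reduces a C6 aldehyde to a ketyl that adds to the β-carbon C5 of an acrylate whose α-carbon is C4 (6-endo closure). The samarium enolate is protonated at C4, giving the hydroxy ester A9.
- For: the substrate derives from a chiral-pool sugar lactone that already carries the C1 methyl branch. The C1, C2 and C3 oxygens therefore arrive with correct relative configuration and already differentiated (acetonide against silyl ether). On this triad it is as strong as or stronger than the chosen route, which needs a ketone reduction for C3. Ketyl additions to acrylates are polarity-matched and reliable.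
- Against: two new stereocentres (C6 and C4) form without an obvious controlling element. The C6 hydroxyl must still be converted into chlorine with the right orientation. C4 carries only an ester, so the 1,1-disubstituted alkene and the C10 and C12 centres must be built linearly next to an epimerisable position. The C1/C2 acetonide would later collide with the protection of the side-chain diol.
- In its place, the chosen strategy offers a short route to the cyclisation substrate from one amino acid, a C3 ketone that directs the chain to C4, and a convergent endgame.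

Key step: step 9

## Route

Remark: the locants C1–C15 defined in the analysis are used for all intermediates; systematic names carry their own locants. Compound 2 is also an article of commerce, which would shorten the longest sequence by one step.

**Ring fragment**

Step 1
Reactants: 1 D-glutamic acid
Product: 2 (2R)-5-oxooxolane-2-carboxylic acid
Conditions: NaNO2, aq. HCl, 0 °C → rt; evaporate, extract with EtOAc
Reagents that add atoms: none
Why: Nitrous acid deamination: the diazonium group is displaced by the neighbouring α-carboxylate to an α-lactone, which the γ-carboxylate opens with a second inversion, so the lactone acid forms with net retention and the future C6 is fixed as R.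

Step 2
Reactants: 2 (2R)-5-oxooxolane-2-carboxylic acid
Product: 4 (5R)-5-acetyloxolan-2-one, via acid chloride 3 (not isolated)
Conditions: (COCl)2, DMF (cat.), CH2Cl2, 0 °C → rt; concentrate; Me2CuLi, Et2O/THF, −78 °C
Reagents that add atoms: lithium dimethylcuprate, [Li+].C[Cu-]C
Why: Acid chloride formation followed by the organocuprate ketone synthesis; at −78 °C the cuprate reacts only with the acyl chloride and leaves the lactone and the new ketone alone, and no base strong enough to epimerise C6 is present.

Step 3
Reactants: 4 (5R)-5-acetyloxolan-2-one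
Product: 5 (5R)-5-(prop-1-en-2-yl)oxolan-2-one
Conditions: Zn, CH2Br2, TiCl4, THF/CH2Cl2, 0 °C → rt
Reagents that add atoms: dibromomethane, BrCBr
Why: Takai–Lombardo methylenation is non-basic and selective for ketones over lactones, so the α-oxygenated centre C6 should not epimerise; the alkene masks the C1 ketone until the ozonolysis of step 8.

Step 4
Reactants: 5 (5R)-5-(prop-1-en-2-yl)oxolan-2-one
Product: 6 (4R)-4-hydroxy-N-methoxy-N,5-dimethylhex-5-enamide
Conditions: MeNH(OMe)·HCl, AlMe3, CH2Cl2, 0 °C → rt
Reagents that add atoms: N,O-dimethylhydroxylamine hydrochloride, CNOC.Cl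
Why: Weinreb aminolysis of the γ-lactone by the aluminium amide frees the C6 hydroxyl and turns C3 into an acyl donor that accepts exactly one organometallic addition.

Step 5
Reactants: 6 (4R)-4-hydroxy-N-methoxy-N,5-dimethylhex-5-enamide
Product: 7 (4R)-4-[(tert-butyldimethylsilyl)oxy]-N-methoxy-N,5-dimethylhex-5-enamide
Conditions: t-BuMe2SiCl, imidazole, DMF, rt
Reagents that add atoms: tert-butyldimethylsilyl chloride, CC(C)(C)[Si](C)(C)Cl
Why: Standard silylation of a secondary allylic alcohol; it prevents relactonisation, and the silyl ether later steers the ring closure and is the precursor of the C6 chloride.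

Step 6
Reactants: 7 (4R)-4-[(tert-butyldimethylsilyl)oxy]-N-methoxy-N,5-dimethylhex-5-enamide
Product: 8 (6R)-6-[(tert-butyldimethylsilyl)oxy]-7-methylocta-1,7-dien-3-one
Conditions: CH2=CHMgBr, THF, 0 °C; inverse quench into cold 1 M HCl
Reagents that add atoms: vinylmagnesium bromide, C=C[Mg]Br
Why: Weinreb ketone synthesis: the chelated tetrahedral intermediate prevents a second addition, and the acidic inverse quench protonates the released hydroxylamine before it can add to the enone.

Step 7
Reactants: 8 (6R)-6-[(tert-butyldimethylsilyl)oxy]-7-methylocta-1,7-dien-3-one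
Product: 9 tert-butyl{[(3R)-5-(2-ethenyl-1,3-dioxolan-2-yl)-2-methylpent-1-en-3-yl]oxy}dimethylsilane
Conditions: (Me3SiOCH2)2, Me3SiOTf (5 mol %), CH2Cl2, −78 → −20 °C; pyridine
Reagents that add atoms: 1,2-bis(trimethylsilyloxy)ethane, C[Si](C)(C)OCCO[Si](C)(C)C
Why: Noyori ketalisation under aprotic conditions converts the vinyl ketone into its dioxolane without conjugate addition or double-bond shift and without loss of the silyl ether; the ketal keeps C3 free of a stereocentre and inert to the reductant of step 9.

Step 8
Reactants: 9 tert-butyl{[(3R)-5-(2-ethenyl-1,3-dioxolan-2-yl)-2-methylpent-1-en-3-yl]oxy}dimethylsilane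
Product: 10 2-{(3R)-3-[(tert-butyldimethylsilyl)oxy]-4-oxopentyl}-1,3-dioxolane-2-carbaldehyde
Conditions: O3, CH2Cl2, −78 °C; PPh3, −78 °C → rt
Reagents that add atoms: ozone, [O-][O+]=O
Why: Ozonolysis with reductive work-up cleaves both terminal alkenes in one operation, the isopropenyl group to the C1 methyl ketone and the vinyl group to the C2 aldehyde; no stereocentre is touched, and the hydrate-prone aldehyde is used at once.

Step 9
Reactants: 10 2-{(3R)-3-[(tert-butyldimethylsilyl)oxy]-4-oxopentyl}-1,3-dioxolane-2-carbaldehyde
Product: 11 (6S,7R,8R)-8-[(tert-butyldimethylsilyl)oxy]-7-methyl-1,4-dioxaspiro[4.5]decane-6,7-diol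
Conditions: SmI2 (3 equiv, 0.1 M in THF), t-BuOH (3 equiv), THF, −78 → −20 °C
Reagents that add atoms: none
Why: SmI2 transfers one electron to the more easily reduced aldehyde, and the C2 ketyl, bound to trivalent samarium, adds to the carbonyl carbon of the C1 methyl ketone that the same Lewis-acidic metal centre activates; a second electron reduces the resulting oxygen radical to the samarium diolate, which t-BuOH protonates. The closest known reaction type is the SmI2-promoted intramolecular pinacol coupling of 1,6-keto aldehydes and dialdehydes bearing α-oxygen substituents to cis-cyclohexane-1,2-diols. The six-membered ring closes in a 6-exo-trig mode, the ketyl carbon attacking the C1=O carbon with the carbonyl oxygen outside the ring. The cis relationship of the two new carbinol centres is controlled by the samarium ion, which bridges both oxygens in the cyclic transition state. The configuration of C1 is controlled by the existing C6 centre: the bulky, electron-rich silyloxy group lies anti to the ketone oxygen (dipole and steric minimisation of the Felkin type), so the C1 oxygen ends trans to the C6 oxygen, and C2 follows through the chelate. C3 is a ketal without hydrogen and exerts no competing bias. The step needs chemoselectivity for cyclisation over plain reduction of the aldehyde and over expulsion of a ketal oxygen from the ketyl, which low temperature, the absence of strongly donating additives and the fast closure onto the chelated ketone should secure. It also needs diastereoselectivity, which the chelate and the C6 silyl ether should secure.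

Step 10
Reactants: 11 (6S,7R,8R)-8-[(tert-butyldimethylsilyl)oxy]-7-methyl-1,4-dioxaspiro[4.5]decane-6,7-diol
Product: 12 (6S,7R,8R)-8-[(tert-butyldimethylsilyl)oxy]-6-[(4-methoxyphenyl)methoxy]-7-methyl-1,4-dioxaspiro[4.5]decan-7-ol
Conditions: NaH (1.1 equiv), 4-MeOC6H4CH2Cl, Bu4NI (cat.), DMF, 0 °C → rt
Reagents that add atoms: 4-methoxybenzyl chloride, COc1ccc(CCl)cc1
Why: Williamson etherification: the secondary C2 hydroxyl is more acidic and far less hindered than the tertiary C1 hydroxyl, so it is alkylated selectively; the 4-methoxybenzyl group is chosen because one oxidation later frees C2–OH together with C10–OH.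

Step 11
Reactants: 12 (6S,7R,8R)-8-[(tert-butyldimethylsilyl)oxy]-6-[(4-methoxyphenyl)methoxy]-7-methyl-1,4-dioxaspiro[4.5]decan-7-ol
Product: 13 tert-butyl({(6S,7R,8R)-6-[(4-methoxyphenyl)methoxy]-7-methyl-7-[(triethylsilyl)oxy]-1,4-dioxaspiro[4.5]decan-8-yl}oxy)dimethylsilane
Conditions: Et3SiOTf, 2,6-lutidine, CH2Cl2, −78 → 0 °C
Reagents that add atoms: triethylsilyl triflate, CC[Si](CC)(CC)OS(=O)(=O)C(F)(F)F
Why: Silyl triflate silylation of a hindered tertiary alcohol; the C1 silyl ether blocks retro-aldol cleavage and acyl transfer in later steps and, with the C6 silyl ether, favours the chair in which both silyloxy groups are axial.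

Step 12
Reactants: 13 tert-butyl({(6S,7R,8R)-6-[(4-methoxyphenyl)methoxy]-7-methyl-7-[(triethylsilyl)oxy]-1,4-dioxaspiro[4.5]decan-8-yl}oxy)dimethylsilane
Product: 14 (2S,3R,4R)-4-[(tert-butyldimethylsilyl)oxy]-2-[(4-methoxyphenyl)methoxy]-3-methyl-3-[(triethylsilyl)oxy]cyclohexan-1-one
Conditions: pyridinium p-toluenesulfonate (0.3 equiv), acetone/H2O (10:1), 60 °C
Reagents that add atoms: water, O
Why: Acid-catalysed ketal hydrolysis with acetone as glycol acceptor; the pyridinium salt is mild enough for the hindered silyl ethers and the benzyl-type ether, and the C3 ketone is released for the coupling.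

**Side-chain fragment**

Step 13
Reactants: 15 L-malic acid
Product: 16 2-[(4S)-2,2-dimethyl-5-oxo-1,3-dioxolan-4-yl]acetic acid
Conditions: Me2C(OMe)2, p-TsOH·H2O (cat.), rt
Reagents that add atoms: 2,2-dimethoxypropane, COC(C)(C)OC
Why: Acetonide-type protection of the α-hydroxy acid as the five-membered dioxolanone leaves the β-carboxyl free and activates the α-carboxyl (the future C13); C12 comes unchanged from the chiral pool.

Step 14
Reactants: 16 2-[(4S)-2,2-dimethyl-5-oxo-1,3-dioxolan-4-yl]acetic acid
Product: 17 (4S)-4-hydroxy-5,5-dimethyloxolan-2-one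
Conditions: MeMgBr (5 equiv), THF, −20 °C → rt; aq. HCl, then concentrate from toluene
Reagents that add atoms: methylmagnesium bromide, C[Mg]Br
Why: Grignard addition to the dioxolanone, an activated ester, occurs twice with loss of acetone and gives the tertiary carbinol C13, while the magnesium carboxylate formed first is inert; on acidification the γ-hydroxy acid lactonises.

Step 15
Reactants: 17 (4S)-4-hydroxy-5,5-dimethyloxolan-2-one
Product: 18 (3S)-3,4-dihydroxy-N-methoxy-N,4-dimethylpentanamide
Conditions: MeNH(OMe)·HCl, AlMe3 (3 equiv), CH2Cl2, 0 °C → rt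
Reagents that add atoms: N,O-dimethylhydroxylamine hydrochloride, CNOC.Cl
Why: Weinreb aminolysis of the lactone as in step 4; the crude diol is carried on at once so that it cannot relactonise.

Step 16
Reactants: 18 (3S)-3,4-dihydroxy-N-methoxy-N,4-dimethylpentanamide
Product: 19 N-methoxy-N-methyl-2-[(4S)-2,2,5,5-tetramethyl-1,3-dioxolan-4-yl]acetamide
Conditions: Me2C(OMe)2, pyridinium p-toluenesulfonate (cat.), CH2Cl2, rt
Reagents that add atoms: 2,2-dimethoxypropane, COC(C)(C)OC
Why: Acetonide formation on the only 1,2-diol; the tetramethyl-substituted dioxolane is robust and stays until the last step.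

Step 17
Reactants: 19 N-methoxy-N-methyl-2-[(4S)-2,2,5,5-tetramethyl-1,3-dioxolan-4-yl]acetamide
Product: 20 1-[(4S)-2,2,5,5-tetramethyl-1,3-dioxolan-4-yl]but-3-en-2-one
Conditions: CH2=CHMgBr, THF, 0 °C; inverse quench into cold 1 M HCl
Reagents that add atoms: vinylmagnesium bromide, C=C[Mg]Br
Why: Weinreb ketone synthesis as in step 6; the vinyl group supplies C8 and C9, and the amide carbonyl becomes C10.

Step 18
Reactants: 20 1-[(4S)-2,2,5,5-tetramethyl-1,3-dioxolan-4-yl]but-3-en-2-one
Product: 22 3-bromo-1-[(4S)-2,2,5,5-tetramethyl-1,3-dioxolan-4-yl]but-3-en-2-one, via dibromo ketone 21 (not isolated)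
Conditions: Br2, CH2Cl2, −78 °C; then Et3N, −78 → 0 °C
Reagents that add atoms: bromine, BrBr
Why: Bromination–dehydrobromination of an enone: bromine adds to the alkene and triethylamine removes the acidic α-hydrogen with loss of the β-bromide (E1cB), which is much faster than enolisation towards C11 and loss of the acetonide oxygen.

Step 19
Reactants: 22 3-bromo-1-[(4S)-2,2,5,5-tetramethyl-1,3-dioxolan-4-yl]but-3-en-2-one
Product: 23 (2S)-3-bromo-1-[(4S)-2,2,5,5-tetramethyl-1,3-dioxolan-4-yl]but-3-en-2-ol
Conditions: (R)-1-methyl-3,3-diphenyltetrahydro-1H,3H-pyrrolo[1,2-c][1,3,2]oxazaborole (20 mol %), BH3·SMe2 (0.7 equiv), THF, −30 °C; MeOH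
Reagents that add atoms: none
Why: CBS reduction: the 1-bromovinyl group takes the large-group position and the methylene chain the small one, so the (R)-oxazaborolidine should deliver hydride to the face that gives the 10S carbinol; reagent control overrides the remote C12 centre and gives the 10,12-anti relationship.

Step 20
Reactants: 23 (2S)-3-bromo-1-[(4S)-2,2,5,5-tetramethyl-1,3-dioxolan-4-yl]but-3-en-2-ol
Product: 24 (4S)-4-{(2S)-3-bromo-2-[(4-methoxyphenyl)methoxy]but-3-en-1-yl}-2,2,5,5-tetramethyl-1,3-dioxolane
Conditions: NaH, 4-MeOC6H4CH2Cl, Bu4NI (cat.), THF/DMF, 0 °C → rt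
Reagents that add atoms: 4-methoxybenzyl chloride, COc1ccc(CCl)cc1
Why: Williamson etherification of the allylic alcohol; an ether and not an ester is needed at C10 because the next step uses a strong base and a zerovalent palladium catalyst.

**Coupling and endgame**

Step 21
Reactants: 14 (2S,3R,4R)-4-[(tert-butyldimethylsilyl)oxy]-2-[(4-methoxyphenyl)methoxy]-3-methyl-3-[(triethylsilyl)oxy]cyclohexan-1-one; 24 (4S)-4-{(2S)-3-bromo-2-[(4-methoxyphenyl)methoxy]but-3-en-1-yl}-2,2,5,5-tetramethyl-1,3-dioxolane
Product: 25 ring ketone (C3=O) carrying the full side chain on C4, with the C1 triethylsilyl ether, the C6 tert-butyldimethylsilyl ether, the C2 and C10 4-methoxybenzyl ethers and the C12,C13 acetonide (1R,2S,4S,6R,10S,12S in target numbering; systematic name and SMILES in the compound list)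
Conditions: LiN(SiMe3)2 (2.2 equiv), toluene, −78 → 0 °C; Pd2(dba)3 (2.5 mol %), P(t-Bu)3 (6 mol %), 24, rt → 45 °C; AcOH, −78 °C
Reagents that add atoms: none
Why: Palladium-catalysed α-alkenylation of a ketone enolate: the kinetic lithium enolate forms at the C4 methylene (C2–H is flanked by the quaternary C1 and deactivated by its oxygen), is transferred to the alkenylpalladium bromide formed from 24 and zerovalent palladium, and reductive elimination makes the C4–C8 bond. C4 is set when the product dienolate is protonated at low temperature: α-protonation along the axial direction of the half-chair that keeps the C1 and C6 silyloxy groups trans-diaxial places the chain equatorial (4S), which is also the more stable epimer, while γ-protonation to the conjugated enone is kinetically slower.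

Step 22
Reactants: 25 ring ketone (C3=O) carrying the full side chain on C4
Product: 26 C3 alcohol of 25, hydroxyl cis to the C2 ether and the C4 chain (1R,2R,3R,4S,6R,10S,12S in target numbering)
Conditions: LiBH(s-Bu)3, THF, −78 °C; then H2O
Reagents that add atoms: none
Why: L-Selectride reduction of a cyclohexanone: the bulky hydride comes from the equatorial direction, the axial approach being closed by the axial C1 silyloxy group, so the C3 hydroxyl forms axial, cis to the C2 oxygen and to the C4 chain (3R).

Step 23
Reactants: 26 C3 alcohol of 25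
Product: 27 C3 acetate of 26 (configuration unchanged)
Conditions: Ac2O, pyridine, 4-(dimethylamino)pyridine (cat.), CH2Cl2, rt
Reagents that add atoms: acetic anhydride, CC(=O)OC(C)=O
Why: Acyl-transfer-catalysed acetylation of the only free hydroxyl; the C3 oxygen is thereby marked as the acetate before the C2 and C10 oxygens are uncovered.

Step 24
Reactants: 27 C3 acetate of 26
Product: 28 C2,C10-diol: 27 without its two 4-methoxybenzyl groups, silyl ethers, acetate and acetonide retained
Conditions: DDQ (2.6 equiv), CH2Cl2/pH 7 buffer (10:1), 0 °C → rt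
Reagents that add atoms: none
Why: Oxidative cleavage of both 4-methoxybenzyl ethers by hydride abstraction and hydrolysis of the oxocarbenium ions; silyl ethers, acetate, acetonide and the 1,1-disubstituted alkene are inert, so exactly the two hydroxyls that become angelates are freed.

Step 25
Reactants: 28 C2,C10-diol
Product: 29 C2,C10-bis-angelate of 28, both esters (2Z)-2-methylbut-2-enoates (1R,2R,3R,4S,6R,10S,12S in target numbering)
Conditions: angelic acid (4 equiv), 2,4,6-trichlorobenzoyl chloride (4 equiv), Et3N, toluene, rt; then 28, 4-(dimethylamino)pyridine (0.5 equiv), toluene, 60 °C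
Reagents that add atoms: angelic acid, C/C=C(/C)C(=O)O
Why: Yamaguchi esterification through the mixed anhydride, the usual way to acylate with angelic acid while keeping the (Z) geometry; both free hydroxyls are secondary, and the tertiary C1 and C13 oxygens are protected.

Step 26
Reactants: 29 C2,C10-bis-angelate of 28
Product: 30 C1,C6-diol: 29 without its two silyl groups (1S,2R,3R,4S,6R,10S,12S in target numbering)
Conditions: HF·pyridine, pyridine, THF, 0 °C → rt
Reagents that add atoms: none
Why: Fluoride-mediated desilylation under buffered acidic conditions removes the C6 and C1 silyl ethers together without acyl migration; the acetonide and the three esters should be stable.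

Step 27
Reactants: 30 C1,C6-diol
Product: 32 C1–C6 epoxide with its oxygen on the face of the C2 and C3 esters (1S,2R,3R,4S,6S,10S,12S in target numbering), via C6 triflate 31 (not isolated)
Conditions: Tf2O (1.2 equiv), pyridine, CH2Cl2, −40 → 0 °C
Reagents that add atoms: none
Why: Selective O-sulfonylation of the secondary C6 hydroxyl in the presence of the tertiary one, followed by intramolecular SN2 displacement by the trans-diaxial C1 hydroxyl (3-exo-tet); C6 is inverted, and no alkoxide is generated, so the neighbouring esters should not migrate.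

Step 28
Reactants: 32 C1–C6 epoxide
Product: 34 target CNP0212201.1, via chlorohydrin acetonide 33 (not isolated)
Conditions: LiCl, AcOH, THF, rt; then aq. HCl (2 M), rt
Reagents that add atoms: lithium chloride, [Li+].[Cl-]
Why: Epoxide opening by halide under weakly acidic, SN2-like conditions: chloride attacks the secondary C6 anti to the oxygen in the trans-diaxial sense of the half-chair with the chain equatorial, while the tertiary C1 is hindered and deactivated by the C2 acyloxy group, so C6–Cl forms trans to C1–OH (6R, net retention from the silyl ether of 11). The aqueous acid then hydrolyses the side-chain acetonide, which the chlorohydrin and the esters tolerate.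

## Compound list

1 | D-glutamic acid, (2R)-2-aminopentanedioic acid | N[C@H](CCC(=O)O)C(=O)O | starting material
2 | (2R)-5-oxooxolane-2-carboxylic acid | OC(=O)[C@H]1CCC(=O)O1 | intermediate
3 | (2R)-5-oxooxolane-2-carbonyl chloride | ClC(=O)[C@H]1CCC(=O)O1 | intermediate (not isolated)
4 | (5R)-5-acetyloxolan-2-one | CC(=O)[C@H]1CCC(=O)O1 | intermediate
5 | (5R)-5-(prop-1-en-2-yl)oxolan-2-one | C=C(C)[C@H]1CCC(=O)O1 | intermediate
6 | (4R)-4-hydroxy-N-methoxy-N,5-dimethylhex-5-enamide | C=C(C)[C@H](O)CCC(=O)N(C)OC | intermediate
7 | (4R)-4-[(tert-butyldimethylsilyl)oxy]-N-methoxy-N,5-dimethylhex-5-enamide | C=C(C)[C@H](O[Si](C)(C)C(C)(C)C)CCC(=O)N(C)OC | intermediate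
8 | (6R)-6-[(tert-butyldimethylsilyl)oxy]-7-methylocta-1,7-dien-3-one | C=C(C)[C@H](O[Si](C)(C)C(C)(C)C)CCC(=O)C=C | intermediate
9 | tert-butyl{[(3R)-5-(2-ethenyl-1,3-dioxolan-2-yl)-2-methylpent-1-en-3-yl]oxy}dimethylsilane | C=C(C)[C@H](O[Si](C)(C)C(C)(C)C)CCC1(C=C)OCCO1 | intermediate
10 | 2-{(3R)-3-[(tert-butyldimethylsilyl)oxy]-4-oxopentyl}-1,3-dioxolane-2-carbaldehyde | CC(=O)[C@H](O[Si](C)(C)C(C)(C)C)CCC1(C=O)OCCO1 | intermediate
11 | (6S,7R,8R)-8-[(tert-butyldimethylsilyl)oxy]-7-methyl-1,4-dioxaspiro[4.5]decane-6,7-diol | C1C[C@@H](O[Si](C)(C)C(C)(C)C)[C@](C)(O)[C@H](O)C12OCCO2 | intermediate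
12 | (6S,7R,8R)-8-[(tert-butyldimethylsilyl)oxy]-6-[(4-methoxyphenyl)methoxy]-7-methyl-1,4-dioxaspiro[4.5]decan-7-ol | C1C[C@@H](O[Si](C)(C)C(C)(C)C)[C@](C)(O)[C@H](OCc3ccc(OC)cc3)C12OCCO2 | intermediate
13 | tert-butyl({(6S,7R,8R)-6-[(4-methoxyphenyl)methoxy]-7-methyl-7-[(triethylsilyl)oxy]-1,4-dioxaspiro[4.5]decan-8-yl}oxy)dimethylsilane | C1C[C@@H](O[Si](C)(C)C(C)(C)C)[C@](C)(O[Si](CC)(CC)CC)[C@H](OCc3ccc(OC)cc3)C12OCCO2 | intermediate
14 | (2S,3R,4R)-4-[(tert-butyldimethylsilyl)oxy]-2-[(4-methoxyphenyl)methoxy]-3-methyl-3-[(triethylsilyl)oxy]cyclohexan-1-one | C1C[C@@H](O[Si](C)(C)C(C)(C)C)[C@](C)(O[Si](CC)(CC)CC)[C@H](OCc2ccc(OC)cc2)C1=O | intermediate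
15 | L-malic acid, (2S)-2-hydroxybutanedioic acid | O=C(O)C[C@H](O)C(=O)O | starting material
16 | 2-[(4S)-2,2-dimethyl-5-oxo-1,3-dioxolan-4-yl]acetic acid | OC(=O)C[C@@H]1OC(C)(C)OC1=O | intermediate
17 | (4S)-4-hydroxy-5,5-dimethyloxolan-2-one | O=C1C[C@H](O)C(C)(C)O1 | intermediate
18 | (3S)-3,4-dihydroxy-N-methoxy-N,4-dimethylpentanamide | CON(C)C(=O)C[C@H](O)C(C)(C)O | intermediate
19 | N-methoxy-N-methyl-2-[(4S)-2,2,5,5-tetramethyl-1,3-dioxolan-4-yl]acetamide | CON(C)C(=O)C[C@@H]1OC(C)(C)OC1(C)C | intermediate
20 | 1-[(4S)-2,2,5,5-tetramethyl-1,3-dioxolan-4-yl]but-3-en-2-one | C=CC(=O)C[C@@H]1OC(C)(C)OC1(C)C | intermediate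
21 | 3,4-dibromo-1-[(4S)-2,2,5,5-tetramethyl-1,3-dioxolan-4-yl]butan-2-one (both C3 epimers) | BrCC(Br)C(=O)C[C@@H]1OC(C)(C)OC1(C)C | intermediate (not isolated)
22 | 3-bromo-1-[(4S)-2,2,5,5-tetramethyl-1,3-dioxolan-4-yl]but-3-en-2-one | C=C(Br)C(=O)C[C@@H]1OC(C)(C)OC1(C)C | intermediate
23 | (2S)-3-bromo-1-[(4S)-2,2,5,5-tetramethyl-1,3-dioxolan-4-yl]but-3-en-2-ol | C=C(Br)[C@@H](O)C[C@@H]1OC(C)(C)OC1(C)C | intermediate
24 | (4S)-4-{(2S)-3-bromo-2-[(4-methoxyphenyl)methoxy]but-3-en-1-yl}-2,2,5,5-tetramethyl-1,3-dioxolane | C=C(Br)[C@@H](OCc1ccc(OC)cc1)C[C@@H]2OC(C)(C)OC2(C)C | intermediate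
25 | (2S,3R,4R,6S)-4-[(tert-butyldimethylsilyl)oxy]-2-[(4-methoxyphenyl)methoxy]-6-{(3S)-3-[(4-methoxyphenyl)methoxy]-4-[(4S)-2,2,5,5-tetramethyl-1,3-dioxolan-4-yl]but-1-en-2-yl}-3-methyl-3-[(triethylsilyl)oxy]cyclohexan-1-one | C=C([C@@H](OCc1ccc(OC)cc1)C[C@@H]2OC(C)(C)OC2(C)C)[C@@H]3C[C@@H](O[Si](C)(C)C(C)(C)C)[C@](C)(O[Si](CC)(CC)CC)[C@H](OCc4ccc(OC)cc4)C3=O | intermediate
26 | (1R,2R,3R,4R,6S)-4-[(tert-butyldimethylsilyl)oxy]-2-[(4-methoxyphenyl)methoxy]-6-{(3S)-3-[(4-methoxyphenyl)methoxy]-4-[(4S)-2,2,5,5-tetramethyl-1,3-dioxolan-4-yl]but-1-en-2-yl}-3-methyl-3-[(triethylsilyl)oxy]cyclohexan-1-ol | C=C([C@@H](OCc1ccc(OC)cc1)C[C@@H]2OC(C)(C)OC2(C)C)[C@@H]3C[C@@H](O[Si](C)(C)C(C)(C)C)[C@](C)(O[Si](CC)(CC)CC)[C@H](OCc4ccc(OC)cc4)[C@@H]3O | intermediate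
27 | acetate of 26, (1R,2R,3R,4R,6S)-configured cyclohexyl acetate | C=C([C@@H](OCc1ccc(OC)cc1)C[C@@H]2OC(C)(C)OC2(C)C)[C@@H]3C[C@@H](O[Si](C)(C)C(C)(C)C)[C@](C)(O[Si](CC)(CC)CC)[C@H](OCc4ccc(OC)cc4)[C@@H]3OC(C)=O | intermediate
28 | (1R,2R,3R,4R,6S)-4-[(tert-butyldimethylsilyl)oxy]-2-hydroxy-6-{(3S)-3-hydroxy-4-[(4S)-2,2,5,5-tetramethyl-1,3-dioxolan-4-yl]but-1-en-2-yl}-3-methyl-3-[(triethylsilyl)oxy]cyclohexyl acetate | C=C([C@@H](O)C[C@@H]2OC(C)(C)OC2(C)C)[C@@H]3C[C@@H](O[Si](C)(C)C(C)(C)C)[C@](C)(O[Si](CC)(CC)CC)[C@H](O)[C@@H]3OC(C)=O | intermediate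
29 | bis[(2Z)-2-methylbut-2-enoate] of 28 at the C2 and C10 hydroxyls (1R,2R,3R,4S,6R,10S,12S in target numbering) | C=C([C@@H](OC(=O)/C(C)=C\C)C[C@@H]2OC(C)(C)OC2(C)C)[C@@H]3C[C@@H](O[Si](C)(C)C(C)(C)C)[C@](C)(O[Si](CC)(CC)CC)[C@H](OC(=O)/C(C)=C\C)[C@@H]3OC(C)=O | intermediate
30 | C1,C6-diol: 3-acetate 2,10-bis-angelate 12,13-acetonide with free C1 and C6 hydroxyls (1S,2R,3R,4S,6R,10S,12S in target numbering) | C=C([C@@H](OC(=O)/C(C)=C\C)C[C@@H]2OC(C)(C)OC2(C)C)[C@@H]3C[C@@H](O)[C@](C)(O)[C@H](OC(=O)/C(C)=C\C)[C@@H]3OC(C)=O | intermediate
31 | C6 trifluoromethanesulfonate of 30 (1R,2R,3R,4S,6R,10S,12S in target numbering) | C=C([C@@H](OC(=O)/C(C)=C\C)C[C@@H]2OC(C)(C)OC2(C)C)[C@@H]3C[C@@H](OS(=O)(=O)C(F)(F)F)[C@](C)(O)[C@H](OC(=O)/C(C)=C\C)[C@@H]3OC(C)=O | intermediate (not isolated)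
32 | C1–C6 epoxide, oxygen on the face of the C2 and C3 esters (1S,2R,3R,4S,6S,10S,12S in target numbering) | C=C([C@@H](OC(=O)/C(C)=C\C)C[C@@H]2OC(C)(C)OC2(C)C)[C@@H]3C[C@@H]4O[C@]4(C)[C@H](OC(=O)/C(C)=C\C)[C@@H]3OC(C)=O | intermediate
33 | 12,13-O-isopropylidene derivative of the target (1R,2R,3R,4S,6R,10S,12S) | C=C([C@@H](OC(=O)/C(C)=C\C)C[C@@H]2OC(C)(C)OC2(C)C)[C@@H]3C[C@@H](Cl)[C@](C)(O)[C@H](OC(=O)/C(C)=C\C)[C@@H]3OC(C)=O | intermediate (not isolated)
34 | CNP0212201.1 (1R,2R,3R,4S,6R,10S,12S) | C=C([C@H](C[C@H](O)C(C)(C)O)OC(=O)/C(C)=C\C)[C@@H]1C[C@@H](Cl)[C@](C)(O)[C@H](OC(=O)/C(C)=C\C)[C@@H]1OC(C)=O | target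

## Step count and least certain steps

Total: 28 steps. Longest linear sequence: 20 steps (steps 1–12 and 21–28, from D-glutamic acid). The side-chain branch takes 8 steps (13–20) before the coupling.

**Step 9 (key step).** The ketyl may simply be reduced further to the primary alcohol, or it may expel a ketal oxygen from C3 before it reaches the ketone. Facial discrimination at C1 may also be incomplete, because the C6 silyl ether is the only stereocontrolling element and the ketal crowds the aldehyde.
Fallback: it sets out from 10 and returns at 11. A McMurry coupling with low-valent titanium (TiCl3, Zn–Cu, DME, reflux) would join the same two carbonyl carbons as the alkene tert-butyldimethyl{[(8R)-7-methyl-1,4-dioxaspiro[4.5]dec-6-en-8-yl]oxy}silane F1. OsO4-catalysed dihydroxylation (N-methylmorpholine N-oxide, acetone/H2O) should then add both hydroxyls to the face opposite the allylic silyloxy group and give 11.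

**Step 21.** Coupling between two hindered partners may be slow at the oxidative addition or reductive elimination stage. Enolisation may leak towards C2, with loss of the C1 silyloxy group. The C8=C9 bond may move into conjugation with the ketone on prolonged exposure to base. Protonation at C4 may occur from the wrong face.
Fallback: it sets out from 14 and 24 and returns at 25. Dehydrogenation of 14 through its lithium enolate with N-tert-butylbenzenesulfinimidoyl chloride would give the enone (4R,5R,6S)-4-[(tert-butyldimethylsilyl)oxy]-6-[(4-methoxyphenyl)methoxy]-5-methyl-5-[(triethylsilyl)oxy]cyclohex-2-en-1-one F2. Iodine and pyridine would convert it into the 2-iodo enone F3. Bromide 24 would be turned by bromine–lithium exchange (t-BuLi, −78 °C) and Bu3SnCl into the alkenylstannane F4. Stille coupling of F3 with F4 (Pd2(dba)3, AsPh3, CuI) would give the cross-conjugated dienone F5. Conjugate reduction of its ring enone with [(Ph3P)CuH]6 and protonation would lead to 25.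

**Step 28 (and step 27 before it).** Chloride may enter at the tertiary C1 if the opening acquires ionisation character. The epoxide may rearrange to a ketone under acid. In step 27 the C6 sulfonate may eliminate or trigger a ring contraction if the ring leaves the diaxial chair.
Fallback: it sets out from 30 and returns at 34, without the epoxide. Oxidation of the C6 hydroxyl (Dess–Martin periodinane) would give the α-hydroxy ketone F6. Axial hydride delivery (NaBH4, CeCl3·7H2O, MeOH, −78 °C) would give the cis-1,6-diol F7. SO2Cl2 and Et3N would close the cyclic sulfate F8. LiCl in DMF can only attack the secondary C6, with inversion, to give the lithium C1 sulfate monoester of the chlorohydrin F9. Aqueous H2SO4 in THF would then hydrolyse the sulfate ester and the acetonide to 34.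

**Step 25.** The angelate may isomerise to the tiglate in the presence of the acyl-transfer catalyst at 60 °C. Acylation of the hindered C2 hydroxyl may stall. The C3 acetate may shift to the free C2 hydroxyl before it is acylated.
Fallback: it sets out from 28 and returns at 29. Both hydroxyls would be acylated with 2-[bis(2,2,2-trifluoroethoxy)phosphoryl]propanoic acid (DCC, 4-(dimethylamino)pyridine) to the bis(phosphonopropanoate) F10. A double Still–Gennari olefination with acetaldehyde (KN(SiMe3)2, 18-crown-6, THF, −78 °C) would then build both (Z)-2-methylbut-2-enoates in place and give 29.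

**Step 12.** Hydrolysis of the ketal may be slow, because the neighbouring C2 oxygen destabilises the oxocarbenium ion. Under forcing conditions the tertiary triethylsilyl ether may be lost.
Fallback: it sets out from 12 and returns at 14, with the order of the two steps reversed. The ketal of 12 would be hydrolysed with stronger aqueous acid (1 M HCl, THF), which the single hindered secondary silyl ether tolerates, to the hydroxy ketone (2S,3R,4R)-4-[(tert-butyldimethylsilyl)oxy]-3-hydroxy-2-[(4-methoxyphenyl)methoxy]-3-methylcyclohexan-1-one F11. The tertiary hydroxyl would then be silylated with Et3SiCl, imidazole and 4-(dimethylamino)pyridine in DMF at 45 °C, conditions that do not enolise the ketone, to give 14.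

## Further compounds

F1 | step 9 | tert-butyldimethyl{[(8R)-7-methyl-1,4-dioxaspiro[4.5]dec-6-en-8-yl]oxy}silane | CC1=CC2(OCCO2)CC[C@H]1O[Si](C)(C)C(C)(C)C
F2 | step 21 | (4R,5R,6S)-4-[(tert-butyldimethylsilyl)oxy]-6-[(4-methoxyphenyl)methoxy]-5-methyl-5-[(triethylsilyl)oxy]cyclohex-2-en-1-one | C1=C[C@@H](O[Si](C)(C)C(C)(C)C)[C@](C)(O[Si](CC)(CC)CC)[C@H](OCc2ccc(OC)cc2)C1=O
F3 | step 21 | (4R,5R,6S)-4-[(tert-butyldimethylsilyl)oxy]-2-iodo-6-[(4-methoxyphenyl)methoxy]-5-methyl-5-[(triethylsilyl)oxy]cyclohex-2-en-1-one | IC1=C[C@@H](O[Si](C)(C)C(C)(C)C)[C@](C)(O[Si](CC)(CC)CC)[C@H](OCc2ccc(OC)cc2)C1=O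
F4 | step 21 | tributyl{(3S)-3-[(4-methoxyphenyl)methoxy]-4-[(4S)-2,2,5,5-tetramethyl-1,3-dioxolan-4-yl]but-1-en-2-yl}stannane | C=C([Sn](CCCC)(CCCC)CCCC)[C@@H](OCc1ccc(OC)cc1)C[C@@H]2OC(C)(C)OC2(C)C
F5 | step 21 | 2-alkenyl enone: 4,5-didehydro derivative of 25 | C=C([C@@H](OCc1ccc(OC)cc1)C[C@@H]2OC(C)(C)OC2(C)C)C3=C[C@@H](O[Si](C)(C)C(C)(C)C)[C@](C)(O[Si](CC)(CC)CC)[C@H](OCc4ccc(OC)cc4)C3=O
F6 | step 28 | C6 ketone of 30 (α-hydroxy ketone) | C=C([C@@H](OC(=O)/C(C)=C\C)C[C@@H]2OC(C)(C)OC2(C)C)[C@@H]3CC(=O)[C@](C)(O)[C@H](OC(=O)/C(C)=C\C)[C@@H]3OC(C)=O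
F7 | step 28 | C6 epimer of 30 (cis-1,6-diol) | C=C([C@@H](OC(=O)/C(C)=C\C)C[C@@H]2OC(C)(C)OC2(C)C)[C@@H]3C[C@H](O)[C@](C)(O)[C@H](OC(=O)/C(C)=C\C)[C@@H]3OC(C)=O
F8 | step 28 | C1,C6 cyclic sulfate of F7 | C=C([C@@H](OC(=O)/C(C)=C\C)C[C@@H]2OC(C)(C)OC2(C)C)[C@@H]3C[C@@H]4OS(=O)(=O)O[C@]4(C)[C@H](OC(=O)/C(C)=C\C)[C@@H]3OC(C)=O
F9 | step 28 | lithium C1 sulfate monoester of chlorohydrin 33 | [Li+].C=C([C@@H](OC(=O)/C(C)=C\C)C[C@@H]2OC(C)(C)OC2(C)C)[C@@H]3C[C@@H](Cl)[C@](C)(OS(=O)(=O)[O-])[C@H](OC(=O)/C(C)=C\C)[C@@H]3OC(C)=O
F10 | step 25 | C2,C10-bis{2-[bis(2,2,2-trifluoroethoxy)phosphoryl]propanoate} of 28 (phosphonate α-carbons as mixtures) | C=C([C@@H](OC(=O)C(C)P(=O)(OCC(F)(F)F)OCC(F)(F)F)C[C@@H]2OC(C)(C)OC2(C)C)[C@@H]3C[C@@H](O[Si](C)(C)C(C)(C)C)[C@](C)(O[Si](CC)(CC)CC)[C@H](OC(=O)C(C)P(=O)(OCC(F)(F)F)OCC(F)(F)F)[C@@H]3OC(C)=O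
F11 | step 12 | (2S,3R,4R)-4-[(tert-butyldimethylsilyl)oxy]-3-hydroxy-2-[(4-methoxyphenyl)methoxy]-3-methylcyclohexan-1-one | C1C[C@@H](O[Si](C)(C)C(C)(C)C)[C@](C)(O)[C@H](OCc2ccc(OC)cc2)C1=O
A1 | alternative 1 | C10 allylic pinacol boronate carrying the full carbon skeleton | C=C([C@H](CC=C(C)C)B2OC(C)(C)C(C)(C)O2)[C@@H]1CC=C(C)[C@H](O[Si](C)(C)C(C)(C)C)[C@@H]1O[Si](C)(C)C(C)(C)C
A2 | alternative 1 | ring alkenyllithium (C8-lithiated cyclohexene bis-silyl ether) | [Li]C(=C)[C@@H]1CC=C(C)[C@H](O[Si](C)(C)C(C)(C)C)[C@@H]1O[Si](C)(C)C(C)(C)C
A3 | alternative 1 | vinylboronic acid pinacol ester | C=CB1OC(C)(C)C(C)(C)O1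
A4 | alternative 1 | 2-methylprop-1-enyl trifluoromethanesulfonate | CC(C)=COS(=O)(=O)C(F)(F)F
A5 | alternative 1 | palladium diacetate, Pd(OAc)2 | CC(=O)[O-].CC(=O)[O-].[Pd+2]
A6 | alternative 2 | methyl 4-chloro-2-oxocyclohexanecarboxylate with C1,C2 acetonide | COC(=O)[C@@H]1C[C@@H](Cl)[C@]2(C)OC(C)(C)O[C@@H]2C1=O
A7 | alternative 2 | manganese triacetate, Mn(OAc)3 | CC(=O)[O-].CC(=O)[O-].CC(=O)[O-].[Mn+3]
A8 | alternative 2 | copper dichloride, CuCl2 | [Cu+2].[Cl-].[Cl-]
A9 | alternative 3 | cyclohexane hydroxy ester with C6 alcohol, C4 ester, C1,C2 acetonide and C3 silyl ether | COC(=O)[C@@H]1C[C@@H](O)[C@]2(C)OC(C)(C)O[C@@H]2[C@@H]1O[Si](C)(C)C(C)(C)C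
A10 | alternative 3 | samarium diiodide, SmI2 | [Sm+2].[I-].[I-]
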